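**Plan**

- Retrosynthetic cuts, in order: (a) the aryl–C(=O) bond of the prenylated resorcinol ketone, giving carboxylic acid 15 and an arylzinc made from bromide 20; (b) the C-2–aryl bond of the cyclohexene (numbered C-1 acyl-bearing, C-2 chalcone aryl, C-3=C-4 with methyl on C-4, C-6 dihydroxyphenyl), giving bridged allylic lactone 9 and a chalcone-bearing arylzinc; (c) the lactone C–O bond and the two Diels–Alder bonds, giving isoprene and a cinnamoyl equivalent; the chalcone enone comes from an aldol condensation.
- Forward: a Diels–Alder reaction builds the cyclohexene with C-1 and C-6; the C-1 carboxyl is tied to C-4 as a temporary 2-oxabicyclo[2.2.2]oct-5-en-3-one; its allylic C–O bond is exchanged for the C-2 aryl group, which frees the acid; acid chloride plus arylzinc gives the ketone; eight MOM groups come off last.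
- Stereochemistry: C-1/C-6 trans follows from the (E)-dienophile, the absolute sense from Cu(OTf)2/t-Bu-box. C-2 comes from the lactone: the bridging oxygen is necessarily cis to the carboxyl and palladium replaces it with inversion, so the aryl group ends trans to the carboxyl and cis to the C-6 aryl. Nothing is epimerised afterwards; the all-trans arrangement is also the thermodynamic one at C-1.
- Enabling feature for the key event: the ketone carbon is exocyclic, bonded to cyclohexene C-1 and to C-1 of the benzene ring that carries the prenyl group at C-3 between the oxygens at C-2 and C-4. It can therefore be carried as a carboxyl carbon (first as C-3 of the temporary lactone, then as an acyl chloride). In 2-prenylresorcinol ring positions 4 and 6 are equivalent, so one bromine fixes where the metal, and hence the acyl group, goes.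

Key step: step 12

Remark: the facial sense of Cu(OTf)2/(S,S)-t-Bu-box in step 3 is assumed by analogy with other two-point-binding dienophiles; the (R,R)-ligand is used if the opposite sense is found.

**Route**

Step 1
Reactants: 1 2,4-dihydroxybenzaldehyde
Product: 2 2,4-bis(methoxymethoxy)benzaldehyde
Conditions: MOMCl, i-Pr2NEt, DMF, 0 °C → rt
Reagents that add atoms: chloromethyl methyl ether, COCCl
Why: O-alkylation of both phenols with the chloromethyl ether gives base- and organometal-stable MOM acetals, the chelated ortho-hydroxyl needing excess reagent.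

Step 2
Reactants: 2 2,4-bis(methoxymethoxy)benzaldehyde; 3 3-hydroxy-3-methylbutan-2-one
Product: 4 (E)-1-[2,4-bis(methoxymethoxy)phenyl]-4-hydroxy-4-methylpent-1-en-3-one
Conditions: LiOH·H2O, MeOH/H2O, rt
Reagents that add atoms: none
Why: Claisen–Schmidt aldol condensation at the only enolisable position (the methyl group) should give the (E)-enone, an α′-hydroxy enone that serves as a chelating cinnamic acid equivalent.

Step 3
Reactants: 4 (E)-α′-hydroxy enone; 5 isoprene
Product: 6 1-[(1R,6R)-6-[2,4-bis(methoxymethoxy)phenyl]-4-methylcyclohex-3-en-1-yl]-2-hydroxy-2-methylpropan-1-one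
Conditions: Cu(OTf)2 (10 mol %), (S,S)-t-Bu-box (11 mol %), isoprene (excess), CH2Cl2, 4 Å MS, rt
Reagents that add atoms: none
Why: Diels–Alder reaction of the enone held s-cis in a five-membered chelate (C=O and OH) on divalent copper: isoprene should add with "para" orientation to the Cα-Re/Cβ-Re face left open by the ligand, setting C-1 and C-6 as (1R,6R), their trans relationship following from the (E)-alkene.

Step 4
Reactants: 6 Diels–Alder ketol
Product: 7 (1R,6R)-6-[2,4-bis(methoxymethoxy)phenyl]-4-methylcyclohex-3-ene-1-carboxylic acid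
Conditions: NaIO4, MeOH/H2O, rt
Reagents that add atoms: sodium periodate, [Na+].[O-]I(=O)(=O)=O (net source of the new carboxyl oxygen)
Why: periodate cleavage of the α-hydroxy ketone (through its hydrate) should release the carboxylic acid and acetone without touching the alkene, the arene or either stereocentre.

Step 5
Reactants: 7 trans cyclohexene acid
Product: 9 (1R,4R,8R)-8-[2,4-bis(methoxymethoxy)phenyl]-1-methyl-2-oxabicyclo[2.2.2]oct-5-en-3-one, via selenolactone 8 (not isolated)
Conditions: PhSeCl, pyridine, CH2Cl2, −78 → 0 °C; then 30% H2O2, 0 °C → rt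
Reagents that add atoms: phenylselenyl chloride, Cl[Se]c1ccccc1 (its PhSe group is present in 8 only)
Why: phenylselenolactonisation (Markovnikov, anti addition) opens the seleniranium ion at the tertiary methyl-bearing carbon, which the C-1 carboxylate can reach only from its own face, so the new C–O stereocentre is fixed cis to the carbonyl by the bicyclo[2.2.2] bridge; selenoxide syn-elimination then has only the CH2 next to the other bridgehead available and should give the allylic lactone.

Step 6
Reactants: 10 1-(2,4-dihydroxyphenyl)ethanone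
Product: 11 1-(2,4-dihydroxy-3-iodophenyl)ethanone
Conditions: I2, HIO3, EtOH/H2O, rt
Reagents that add atoms: iodine, II; iodic acid, O[I](=O)=O
Why: electrophilic aromatic iodination should go to the carbon flanked by both hydroxyl groups (doubly ortho-activated, as in the iodination of resorcinol itself), mono-iodination being held by stoichiometry.

Step 7
Reactants: 11 1-(2,4-dihydroxy-3-iodophenyl)ethanone
Product: 12 1-[3-iodo-2,4-bis(methoxymethoxy)phenyl]ethanone
Conditions: MOMCl, i-Pr2NEt, DMF, 0 → 50 °C
Reagents that add atoms: chloromethyl methyl ether, COCCl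
Why: MOM acetalisation of both phenols, with warming for the hindered chelated hydroxyl between iodine and the acetyl group.

Step 8
Reactants: 12 1-[3-iodo-2,4-bis(methoxymethoxy)phenyl]ethanone; 2 2,4-bis(methoxymethoxy)benzaldehyde
Product: 13 (E)-1-[3-iodo-2,4-bis(methoxymethoxy)phenyl]-3-[2,4-bis(methoxymethoxy)phenyl]prop-2-en-1-one
Conditions: KOH, EtOH, rt
Reagents that add atoms: none
Why: Claisen–Schmidt condensation of the methyl ketone with the non-enolisable aldehyde should give the (E)-chalcone, the aryl iodide and MOM ethers being inert to hydroxide.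

Step 9
Reactants: 13 (E)-iodochalcone; 9 bridged allylic lactone
Product: 15 (1S,2S,6R)-2-[3-[(E)-3-[2,4-bis(methoxymethoxy)phenyl]prop-2-enoyl]-2,6-bis(methoxymethoxy)phenyl]-6-[2,4-bis(methoxymethoxy)phenyl]-4-methylcyclohex-3-ene-1-carboxylic acid, via arylzinc iodide 14 (not isolated)
Conditions: 13, Zn dust, LiCl, THF, 40 °C; then 9, Pd(PPh3)4 (5 mol %), THF, 0 °C → rt; cold 0.5 M HCl work-up
Reagents that add atoms: zinc, [Zn] (present in 14 only)
Why: zinc insertion into the aryl iodide (ketone and enone tolerated) is followed by Tsuji–Trost ionisation and Negishi-type allyl–aryl coupling: zerovalent palladium displaces the allylic lactone oxygen with inversion and the aryl group is delivered from the metal to the secondary allyl terminus (the methyl-bearing terminus would give a quaternary centre), on the face opposite the former lactone bridge, so the new C-2 stereocentre should be trans to the C-1 carboxyl and cis to the C-6 aryl group, with the double bond at C-3/C-4.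

Step 10
Reactants: 16 4-bromobenzene-1,3-diol
Product: 17 1-bromo-2,4-bis(methoxymethoxy)benzene
Conditions: MOMCl, i-Pr2NEt, CH2Cl2, 0 °C → rt
Reagents that add atoms: chloromethyl methyl ether, COCCl
Why: MOM acetalisation of both phenols, which also installs the two directing groups for the next metalation.

Step 11
Reactants: 17 1-bromo-2,4-bis(methoxymethoxy)benzene; 18 1-bromo-3-methylbut-2-ene
Product: 20 1-bromo-2,4-bis(methoxymethoxy)-3-(3-methylbut-2-en-1-yl)benzene, via aryllithium 19 (not isolated)
Conditions: LiN(i-Pr)2, THF, −78 °C; then CuBr·SMe2 (10 mol %), prenyl bromide, −78 → 0 °C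
Reagents that add atoms: lithium diisopropylamide, [Li+].CC(C)[N-]C(C)C (lithium present in 19 only)
Why: directed ortho-metalation removes the most acidic proton, the one between the two MOM ethers (an amide base does not exchange the bromine), and copper-assisted SN2 allylation with prenyl bromide should place the prenyl group between the two oxygens.

Step 12
Reactants: 15 all-trans cyclohexene carboxylic acid; 20 1-bromo-2,4-bis(methoxymethoxy)-3-(3-methylbut-2-en-1-yl)benzene
Product: 23 octakis(methoxymethyl) ether of kuwanon I, via acid chloride 21 (not isolated), via arylzinc chloride 22 (not isolated)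
Conditions: 15, 1-chloro-N,N,2-trimethylprop-1-en-1-amine, CH2Cl2, 0 °C → rt; 20, Mg, LiCl, ZnCl2, THF, rt; then combine, Pd(PPh3)4 (5 mol %), THF, 0 °C → rt
Reagents that add atoms: 1-chloro-N,N,2-trimethylprop-1-en-1-amine, CC(C)=C(Cl)N(C)C (its chlorine is present in 21 only); zinc chloride, Cl[Zn]Cl (zinc and chlorine present in 22 only)
Why: the acid is converted under neutral conditions into the acyl chloride, zerovalent palladium inserts into its C–Cl bond, the aryl group is transferred from zinc (made by magnesium insertion with in-situ transmetalation) and reductive elimination forms the aryl–C(=O) bond. The closest known reaction type is the Negishi acylation (palladium-catalysed ketone synthesis from acid chlorides and organozinc reagents). No ring is closed and no stereocentre is created: C-1, C-2 and C-6 are carried through, and neither reagent is basic. Should C-1 nevertheless pass through a ketene or enol, the same isomer is expected, because the acyl group between two cis, equatorial aryl groups is the thermodynamic arrangement. The step needs chemoselectivity for the acyl chloride over the chalcone enone, its ketone and eight acetals, which the unreactivity of arylzinc halides toward ketones and enones and the fast insertion of palladium into C(O)–Cl should secure. It also needs one defined arene position, which is fixed by the C–Zn bond made from the C–Br bond of 20 (ortho to one MOM ether, para to the other).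

Step 13
Reactants: 23 octakis(methoxymethyl) ether of kuwanon I
Product: 24 kuwanon I
Conditions: 3 M HCl (aq.)/MeOH, THF, rt, argon
Reagents that add atoms: none
Why: acid-catalysed acetal exchange with methanol should remove all eight MOM groups under conditions mild enough to leave the prenyl group, the 2′-hydroxychalcone and the three stereocentres unchanged.

**Compound list**

1 | 2,4-dihydroxybenzaldehyde | O=Cc1ccc(O)cc1O | starting material
2 | 2,4-bis(methoxymethoxy)benzaldehyde | COCOc1ccc(C=O)c(OCOC)c1 | intermediate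
3 | 3-hydroxy-3-methylbutan-2-one | CC(=O)C(C)(C)O | starting material
4 | (E)-1-[2,4-bis(methoxymethoxy)phenyl]-4-hydroxy-4-methylpent-1-en-3-one | CC(C)(O)C(=O)/C=C/c1ccc(OCOC)cc1OCOC | intermediate
5 | isoprene (2-methylbuta-1,3-diene) | C=CC(C)=C | starting material
6 | 1-[(1R,6R)-6-[2,4-bis(methoxymethoxy)phenyl]-4-methylcyclohex-3-en-1-yl]-2-hydroxy-2-methylpropan-1-one (acyl and aryl trans) | CC(C)(O)C(=O)[C@@H]1CC=C(C)C[C@H]1c1ccc(OCOC)cc1OCOC | intermediate
7 | (1R,6R)-6-[2,4-bis(methoxymethoxy)phenyl]-4-methylcyclohex-3-ene-1-carboxylic acid | OC(=O)[C@@H]1CC=C(C)C[C@H]1c1ccc(OCOC)cc1OCOC | intermediate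
8 | (1R,4R,5R,7R)-5-[2,4-bis(methoxymethoxy)phenyl]-1-methyl-7-(phenylselanyl)-2-oxabicyclo[2.2.2]octan-3-one (selenolactone; PhSe anti to the lactone oxygen) | O=C1O[C@@]2(C)[C@H]([Se]c3ccccc3)C[C@@H]1[C@H](c1ccc(OCOC)cc1OCOC)C2 | intermediate
9 | (1R,4R,8R)-8-[2,4-bis(methoxymethoxy)phenyl]-1-methyl-2-oxabicyclo[2.2.2]oct-5-en-3-one (aryl on the side of the alkene bridge, away from the lactone bridge) | O=C1O[C@@]2(C)C=C[C@@H]1[C@H](c1ccc(OCOC)cc1OCOC)C2 | intermediate
10 | 1-(2,4-dihydroxyphenyl)ethanone | CC(=O)c1ccc(O)cc1O | starting material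
11 | 1-(2,4-dihydroxy-3-iodophenyl)ethanone | CC(=O)c1ccc(O)c(I)c1O | intermediate
12 | 1-[3-iodo-2,4-bis(methoxymethoxy)phenyl]ethanone | CC(=O)c1ccc(OCOC)c(I)c1OCOC | intermediate
13 | (E)-1-[3-iodo-2,4-bis(methoxymethoxy)phenyl]-3-[2,4-bis(methoxymethoxy)phenyl]prop-2-en-1-one | O=C(/C=C/c1ccc(OCOC)cc1OCOC)c1ccc(OCOC)c(I)c1OCOC | intermediate
14 | [3-[(E)-3-[2,4-bis(methoxymethoxy)phenyl]prop-2-enoyl]-2,6-bis(methoxymethoxy)phenyl]zinc iodide | O=C(/C=C/c1ccc(OCOC)cc1OCOC)c1ccc(OCOC)c([Zn]I)c1OCOC | intermediate
15 | (1S,2S,6R)-2-[3-[(E)-3-[2,4-bis(methoxymethoxy)phenyl]prop-2-enoyl]-2,6-bis(methoxymethoxy)phenyl]-6-[2,4-bis(methoxymethoxy)phenyl]-4-methylcyclohex-3-ene-1-carboxylic acid (carboxyl trans to both aryl groups) | OC(=O)[C@@H]1[C@@H](c2c(OCOC)ccc(C(=O)/C=C/c3ccc(OCOC)cc3OCOC)c2OCOC)C=C(C)C[C@H]1c1ccc(OCOC)cc1OCOC | intermediate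
16 | 4-bromobenzene-1,3-diol | Oc1ccc(Br)c(O)c1 | starting material
17 | 1-bromo-2,4-bis(methoxymethoxy)benzene | COCOc1ccc(Br)c(OCOC)c1 | intermediate
18 | 1-bromo-3-methylbut-2-ene (prenyl bromide) | CC(C)=CCBr | starting material
19 | [3-bromo-2,6-bis(methoxymethoxy)phenyl]lithium | COCOc1ccc(Br)c(OCOC)c1[Li] | intermediate
20 | 1-bromo-2,4-bis(methoxymethoxy)-3-(3-methylbut-2-en-1-yl)benzene | CC(C)=CCc1c(OCOC)ccc(Br)c1OCOC | intermediate
21 | (1S,2S,6R)-2-[3-[(E)-3-[2,4-bis(methoxymethoxy)phenyl]prop-2-enoyl]-2,6-bis(methoxymethoxy)phenyl]-6-[2,4-bis(methoxymethoxy)phenyl]-4-methylcyclohex-3-ene-1-carbonyl chloride | ClC(=O)[C@@H]1[C@@H](c2c(OCOC)ccc(C(=O)/C=C/c3ccc(OCOC)cc3OCOC)c2OCOC)C=C(C)C[C@H]1c1ccc(OCOC)cc1OCOC | intermediate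
22 | [2,4-bis(methoxymethoxy)-3-(3-methylbut-2-en-1-yl)phenyl]zinc chloride | CC(C)=CCc1c(OCOC)ccc([Zn]Cl)c1OCOC | intermediate
23 | (E)-1-[3-[(1S,5R,6S)-6-[2,4-bis(methoxymethoxy)-3-(3-methylbut-2-en-1-yl)benzoyl]-5-[2,4-bis(methoxymethoxy)phenyl]-3-methylcyclohex-2-en-1-yl]-2,4-bis(methoxymethoxy)phenyl]-3-[2,4-bis(methoxymethoxy)phenyl]prop-2-en-1-one | CC(C)=CCc1c(OCOC)ccc(C(=O)[C@@H]2[C@@H](c3c(OCOC)ccc(C(=O)/C=C/c4ccc(OCOC)cc4OCOC)c3OCOC)C=C(C)C[C@H]2c2ccc(OCOC)cc2OCOC)c1OCOC | intermediate
24 | kuwanon I, (E)-1-[3-[(1S,5R,6S)-6-[2,4-dihydroxy-3-(3-methylbut-2-en-1-yl)benzoyl]-5-(2,4-dihydroxyphenyl)-3-methylcyclohex-2-en-1-yl]-2,4-dihydroxyphenyl]-3-(2,4-dihydroxyphenyl)prop-2-en-1-one | CC(C)=CCc1c(O)ccc(C(=O)[C@@H]2[C@@H](c3c(O)ccc(C(=O)/C=C/c4ccc(O)cc4O)c3O)C=C(C)C[C@H]2c2ccc(O)cc2O)c1O | target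

**Step count and risks**

Total step count: 13 (compounds 8, 14, 19, 21 and 22 are not isolated).
Longest linear sequence: 8 steps (1, 2, 3, 4, 5, 9, 12, 13).

Steps most likely to fail:

1. Step 9. The C-8 aryl group of 9 shields the alkene face that palladium must approach, so ionisation may be slow. Once the allyl complex has formed, transfer of the doubly ortho-substituted aryl group is slow and may be outrun by β-hydride elimination to a cyclohexadiene or by aryl transfer to the methyl-bearing terminus. The fallback sets out from 12 and 4 and comes back at 15, using the Diels–Alder reaction of an aryl diene that is usual for this family of adducts. A Heck reaction of 12 with 2-methylbut-3-en-2-ol (Pd(OAc)2, P(o-tol)3, Et3N, DMF, 100 °C) should give the tertiary allylic alcohol (E)-1-[3-(3-hydroxy-3-methylbut-1-en-1-yl)-2,4-bis(methoxymethoxy)phenyl]ethanone F1. Dehydration with the Burgess reagent should give the diene 1-[2,4-bis(methoxymethoxy)-3-[(E)-3-methylbuta-1,3-dien-1-yl]phenyl]ethanone F2. Its Diels–Alder reaction with 4 under the conditions of step 3 (or thermally) is expected to give both C-2 epimers, and the trans,trans ketol F3 is separated by chromatography. NaIO4 then cleaves it to the acetyl-bearing acid F4, and Claisen–Schmidt condensation of F4 with 2 (KOH, EtOH) gives 15. The price is the loss of control at C-2.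

2. Step 3. Donation from the two alkoxy groups lowers the reactivity of the β-aryl enone, so cycloaddition may be slower than polymerisation of isoprene, and an unchelated acid-catalysed pathway may erode facial selectivity. The fallback sets out from 5 and 17 and comes back at 7, setting C-6 by conjugate addition instead of cycloaddition. The AlCl3-promoted Diels–Alder reaction of 5 with methyl propiolate should give methyl 4-methylcyclohexa-1,4-diene-1-carboxylate F5. Bromine–lithium exchange of 17 (n-BuLi, THF, −78 °C), B(OiPr)3 and aqueous work-up give [2,4-bis(methoxymethoxy)phenyl]boronic acid F6. Rhodium-catalysed asymmetric 1,4-addition of F6 to F5 ([Rh(acac)(C2H4)2], (S)-BINAP or its antipode as required, dioxane/H2O), followed by NaOMe/MeOH equilibration at C-1, should give the trans ester methyl (1R,6R)-6-[2,4-bis(methoxymethoxy)phenyl]-4-methylcyclohex-3-ene-1-carboxylate F7. LiOH (THF/H2O) then gives 7.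

3. Step 12. The acyl chloride is flanked by two aryl-bearing carbons, so oxidative addition and transmetalation may be slow. Loss of HCl to a ketene, or attack of a neighbouring aryl MOM-ether oxygen on the acyl chloride (lactone formation with loss of that MOM group), may then compete. The fallback sets out from 15 and 20 and comes back at 23 by a Liebeskind–Srogl coupling, which uses a far less electrophilic acyl donor under base-free conditions. Compound 15 is converted with EtSH, dicyclohexylcarbodiimide and catalytic DMAP (CH2Cl2, 0 °C) into the S-ethyl thioester F8. Compound 20 is converted by bromine–lithium exchange (n-BuLi, −78 °C), B(OiPr)3 and aqueous work-up into [2,4-bis(methoxymethoxy)-3-(3-methylbut-2-en-1-yl)phenyl]boronic acid F9. Coupling of F8 with F9 (Pd2(dba)3, tri(2-furyl)phosphine, monovalent copper thiophene-2-carboxylate CuO2CC4H3S, THF, 50 °C) should give 23.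

**Further compounds**

F1 | step 9 | (E)-1-[3-(3-hydroxy-3-methylbut-1-en-1-yl)-2,4-bis(methoxymethoxy)phenyl]ethanone | CC(=O)c1ccc(OCOC)c(/C=C/C(C)(C)O)c1OCOC
F2 | step 9 | 1-[2,4-bis(methoxymethoxy)-3-[(E)-3-methylbuta-1,3-dien-1-yl]phenyl]ethanone | CC(=O)c1ccc(OCOC)c(/C=C/C(C)=C)c1OCOC
F3 | step 9 | 1-[(1S,2S,6R)-2-[3-acetyl-2,6-bis(methoxymethoxy)phenyl]-6-[2,4-bis(methoxymethoxy)phenyl]-4-methylcyclohex-3-en-1-yl]-2-hydroxy-2-methylpropan-1-one | CC(C)(O)C(=O)[C@@H]1[C@@H](c2c(OCOC)ccc(C(C)=O)c2OCOC)C=C(C)C[C@H]1c1ccc(OCOC)cc1OCOC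
F4 | step 9 | (1S,2S,6R)-2-[3-acetyl-2,6-bis(methoxymethoxy)phenyl]-6-[2,4-bis(methoxymethoxy)phenyl]-4-methylcyclohex-3-ene-1-carboxylic acid | OC(=O)[C@@H]1[C@@H](c2c(OCOC)ccc(C(C)=O)c2OCOC)C=C(C)C[C@H]1c1ccc(OCOC)cc1OCOC
F5 | step 3 | methyl 4-methylcyclohexa-1,4-diene-1-carboxylate | COC(=O)C1=CCC(C)=CC1
F6 | step 3 | [2,4-bis(methoxymethoxy)phenyl]boronic acid | COCOc1ccc(B(O)O)c(OCOC)c1
F7 | step 3 | methyl (1R,6R)-6-[2,4-bis(methoxymethoxy)phenyl]-4-methylcyclohex-3-ene-1-carboxylate | COC(=O)[C@@H]1CC=C(C)C[C@H]1c1ccc(OCOC)cc1OCOC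
F8 | step 12 | S-ethyl (1S,2S,6R)-2-[3-[(E)-3-[2,4-bis(methoxymethoxy)phenyl]prop-2-enoyl]-2,6-bis(methoxymethoxy)phenyl]-6-[2,4-bis(methoxymethoxy)phenyl]-4-methylcyclohex-3-ene-1-carbothioate | CCSC(=O)[C@@H]1[C@@H](c2c(OCOC)ccc(C(=O)/C=C/c3ccc(OCOC)cc3OCOC)c2OCOC)C=C(C)C[C@H]1c1ccc(OCOC)cc1OCOC
F9 | step 12 | [2,4-bis(methoxymethoxy)-3-(3-methylbut-2-en-1-yl)phenyl]boronic acid | CC(C)=CCc1c(OCOC)ccc(B(O)O)c1OCOC
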